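## Analysis of the target

The target 11 is a single oxolane ring in which every carbon is substituted: two identical 4-hydroxy-3,5-dimethoxyphenyl groups sit on C2 and C5 and two hydroxymethyl groups on C3 and C4. The ring is numbered O1, C2 to C5, with C2 the (S)-configured aryl carbon. The configuration is (2S,3S,4S,5R): the aryl groups are 2,5-cis and the hydroxymethyl groups 3,4-trans, so C2/C3 is cis and C4/C5 is trans. The constitution is symmetric, but this arrangement has no symmetry element, so the two halves must be told apart at one benzylic carbon only. The ring oxygen lies between two electron-rich benzylic carbons, so acid can ionise C2–O1 or C5–O1 and let the crowded 2,3-cis centre relax to the all-trans isomer; hydrogenolysis threatens the same bonds. The flanked phenols are easily oxidised and, as phenoxides, can expel a leaving group from the para benzylic position. Each hydroxymethyl group is 1,4 to the far benzylic carbon, so open-chain precursors tend to close to a bicyclic furofuran instead. The difficulty is therefore to set four contiguous stereocentres, one of them in the less stable cis relationship, under kinetic control and in one absolute sense. The strategy rests on the C3–C4 bond: it joins two identical aryl–C3 halves, each with the skeleton of sinapic acid 1, through their side-chain carbons C8 and C8′ (the carbons α to the carboxyl groups).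

## Retrosynthetic reasoning

11 from 10. The last disconnection removes four O–Si bonds. Both phenols and both primary alcohols carry the same silyl group, so that one mild, non-acidic and non-reductive desilylation unmasks everything and the doubly benzylic ring ether of 10 is never exposed to acid or to hydrogenation.

10 from 8 through 9. The O1–C2 bond is cut. This leads back to the C2-symmetric diol 8, in which both benzylic carbons have the same configuration. Because of the symmetry, inversion at either benzylic carbon gives the same 2,5-cis-3,4-trans oxolane, so no selective activation is needed. The forward reaction must be a clean intramolecular SN2 displacement (Mitsunobu cyclodehydration through the oxyphosphonium ion 9). The primary hydroxyls have to be masked, otherwise they would attack the benzylic carbons and give the furofuran skeleton.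

8 from 7 and 4. Two primary O–Si bonds are removed. The silyl chloride 4 distinguishes the two primary alcohols of the tetraol 7 from the two hindered benzylic alcohols on steric grounds.

7 from 6. The two hydroxymethyl groups and the two benzylic hydroxyls of 7 are read as the reduced form of two γ-lactones. In 6 each benzylic oxygen is acylated by the carboxyl carbon of the other half. These acyl C–O bonds are not in the target. They serve to lock the relative configuration of all four centres in a rigid cis-fused bicycle, and a hydride reduction removes them without touching a stereocentre.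

6 from 5, and 5 from 3 and 4. The single enantiomer 6 is taken from the racemate 5 by resolution, because nothing is known that steers the absolute sense of the radical pairing for this acid. The resolution is placed here because 5 is rigid, soluble and early, so no later step is run on unwanted material. Silyl ethers are chosen for the phenols of 3 because they can be put on under conditions too weakly basic to form a phenoxide. A phenoxide of 3 would expel the para benzylic carboxylate and open the lactone.

3 from two molecules of 1 through 2. The C3–C4 bond of the target (C8–C8′ of two molecules of 1) and the two benzylic C–O bonds are cut together. This is the retron of an oxidative phenol coupling under aerobic enzymatic oxidation: the two methoxy groups of 1 block every ring position at which a radical could otherwise couple, so the side-chain carbon is the only carbon site left. The bis(quinone methide) 2 is trapped by its own carboxyl groups. The step gives the whole carbon skeleton, both temporary rings and the relative configuration of four stereocentres from a commodity acid in one operation.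

## Alternatives that were turned down

Alternative 1: Both aryl–carbon bonds (C2–aryl and C5–aryl) are cut. In the forward direction two equivalents of the aryllithium A3 add to the enantiopure C2-symmetric bis(N-methoxy-N-methylamide) A2 and give the 1,4-diketone A1.
- For it: the absolute configuration at C3 and C4 comes from A2, so no resolution is needed and no half of the material is lost. On this point it is stronger than the chosen route. It is convergent, and its benzyl ethers would all fall in one hydrogenolysis.
- Against it: both stereocentres of A1 are α to an aryl ketone and can epimerise to the meso compound under the basic conditions of its formation, and enolisation of A2 by the basic A3 competes with addition.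
- The benzylic centres are still unset in A1. Two ketone reductions under 1,2-induction lead to a C2-symmetric diol of the same kind as 8, so the invertive ring closure is not avoided. Reducing the two carbonyls in opposite senses has no handle in the substrate.
- A2 is not a commodity and needs its own asymmetric synthesis, so the route would be longer than seven steps.
- In exchange for the resolution, the chosen route sets the benzylic centres in the skeleton-forming step, has no epimerisable intermediate, and starts from a commercial acid.

Alternative 2: The C2–C3 ring bond is cut. A silyl triflate Lewis acid opens the 2,4-diaryl-4,5-dihydro-1,3-dioxepin A5 to an oxocarbenium ion tethered to an enol, which recloses by C–C bond formation to the 2,3-cis oxolane-3-carbaldehyde A4.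
- For it: the 2,3-cis relationship is created kinetically in a C–C bond-forming step, with no SN2 reaction at an electron-rich benzylic carbon. On this point it is stronger than the Mitsunobu closure of the chosen route. A4 already has the target configuration at all four ring carbons, with the absolute configuration drawn from A5.
- Against it: A5 needs an enantioselective synthesis of a 4,5-trans diol fragment, an acetalisation and a double-bond shift to the enol acetal. Together with the later aldehyde reduction and deprotections the sequence would be roughly twice as long.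
- The aryl groups are very electron-rich. The Lewis acid can ionise the benzylic C4–O bond of A5 as well as the acetal, and can reopen A4, so leakage at C5 and equilibration to 2,3-trans are to be expected.
- It differentiates the C3 and C4 substituents (formyl and silyloxymethyl) although the target has the same group on both.
- The chosen route uses the hidden symmetry instead and reaches the full skeleton in one step.

Alternative 3: The C4–C5 and O1–C5 bonds are cut. A chiral sulfonium benzylide such as A8 adds to the alkylidene β-keto ester A7, and the enolate oxygen displaces the sulfide to close the trans-4,5-dihydrofuran A6.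
- For it: it is convergent and the chiral sulfur reagent sets C4 and C5 in the right trans relationship and absolute sense without a resolution. On these points it is stronger than the chosen route.
- Against it: C2 and C3 of A6 are still a tetrasubstituted, aryl-conjugated enol ether double bond. The target needs hydrogen delivered to the face syn to the C4 substituent and anti to the C5 aryl group. Each face carries one substituent, so the substrate gives no clear bias.
- Hydrogenation forcing enough to reduce this alkene would also attack the benzyl ethers and the benzylic C5–O bond. Epimerising C3 afterwards would give 2,3-trans, which is wrong.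
- Ester reduction and two kinds of deprotection follow.
- The chosen route sets all four centres relative to each other in the dimerisation and needs only one stereochemical correction, which the symmetry of 8 makes unambiguous.

Key step: step 1

Remark on the chemistry: the dimerisation is taken to give the racemate, since nothing chiral takes part in the radical pairing. Compounds 2, 3 and 5 are therefore racemic and are named and drawn as the enantiomer that step 3 keeps.

## Steps

Step 1
Reactants: 1 sinapic acid, (E)-3-(4-hydroxy-3,5-dimethoxyphenyl)prop-2-enoic acid (two molecules)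
Product: 3 rac-(1R,2R,5R,6R)-2,6-bis(4-hydroxy-3,5-dimethoxyphenyl)-3,7-dioxabicyclo[3.3.0]octane-4,8-dione (cis-fused; both aryl groups exo), via racemic bis(quinone methide) diacid 2 (not isolated)
Conditions: laccase (Trametes versicolor), O2 (air), NaOAc/AcOH buffer pH 4.5, acetone co-solvent, 25 °C
Reagents that add atoms: none
Why: Oxidative phenol coupling (laccase/O2 dehydrodimerisation, a known reaction of this very acid in racemic form, also brought about by FeCl3/O2): the enzyme takes one electron and one proton from each phenol, and the radical carries spin on the phenol oxygen, on C1 and on the side-chain carbon C8. The ring positions next to the phenol carry methoxy groups, so carbon–carbon coupling can only join the two C8 atoms; this makes the future C3–C4 bond and gives the bis(quinone methide) 2. Each carboxyl oxygen of 2 then adds to the benzylic carbon of the other half in a 5-exo-trig conjugate addition (the exocyclic C7=C1 bond of the quinone methide lies outside the ring being formed), and both lactone rings close in this way while both arenes are restored. The two ring-fusion centres are set in the radical pairing, since only the like-configured form of 2 can close twice to a cis-fused bicycle, and the unlike (meso) pairing is lost to by-products. The two benzylic centres are set in the lactonisations, where each aryl group takes the convex face of the folding bicycle, and the reversibility of carboxylate addition to a quinone methide lets them settle in this more stable exo position. Nothing chiral steers the pairing, so 3 forms as the racemate and the absolute configuration is left to step 3. The step needs chemoselectivity against further oxidation of the product phenols and against base-induced rearrangement to the aryldihydronaphthalene diacid; the acidic buffer and the low solubility of 3, which should precipitate, are relied on for both.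

Step 2
Reactants: 3 rac-dilactone; 4 tert-butyldimethylsilyl chloride
Product: 5 rac-(1R,2R,5R,6R)-2,6-bis[4-(tert-butyldimethylsilyloxy)-3,5-dimethoxyphenyl]-3,7-dioxabicyclo[3.3.0]octane-4,8-dione
Conditions: TBSCl, imidazole, DMF, 0 °C to rt
Reagents that add atoms: tert-butyldimethylsilyl chloride (4), CC(C)(C)[Si](C)(C)Cl
Why: Silylation of a phenol through the N-silylimidazolium ion; imidazole is too weak a base to form the phenoxide, which would expel the para benzylic carboxylate and open the lactone, and no stereocentre is touched.

Step 3
Reactants: 5 racemic bis(silyl ether)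
Product: 6 (1R,2R,5R,6R)-2,6-bis[4-(tert-butyldimethylsilyloxy)-3,5-dimethoxyphenyl]-3,7-dioxabicyclo[3.3.0]octane-4,8-dione
Conditions: preparative HPLC, cellulose tris(3,5-dimethylphenylcarbamate) on silica, hexane/i-PrOH, 25 °C
Reagents that add atoms: none
Why: Resolution by chromatography on a polysaccharide carbamate phase, a standard way of separating rigid aryl lactone enantiomers; no bond is changed, and the (1R,2R,5R,6R) fraction is to be assigned by X-ray diffraction with silicon as anomalous scatterer or by its chiroptical data.

Step 4
Reactants: 6 (1R,2R,5R,6R)-dilactone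
Product: 7 (1R,2S,3S,4R)-1,4-bis[4-(tert-butyldimethylsilyloxy)-3,5-dimethoxyphenyl]-2,3-bis(hydroxymethyl)butane-1,4-diol
Conditions: LiAlH4, THF, 0 °C; then Na2SO4·10H2O
Reagents that add atoms: none
Why: Hydride reduction of both γ-lactones to 1,4-diols; the benzylic C–O bonds and the ring-fusion C–H bonds are not touched, so all four stereocentres are carried over (two descriptors change only because the priorities change), and the neutral quench avoids acid-induced closure to the furofuran and alkaline loss of the aryl silyl ethers.

Step 5
Reactants: 7 tetraol; 4 tert-butyldimethylsilyl chloride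
Product: 8 (1R,2S,3S,4R)-1,4-bis[4-(tert-butyldimethylsilyloxy)-3,5-dimethoxyphenyl]-2,3-bis[(tert-butyldimethylsilyloxy)methyl]butane-1,4-diol
Conditions: TBSCl (2.2 equiv), imidazole, DMF, −20 to 0 °C
Reagents that add atoms: tert-butyldimethylsilyl chloride (4), CC(C)(C)[Si](C)(C)Cl
Why: Selective silylation of the two primary alcohols beside two hindered secondary benzylic alcohols, on steric grounds with a bulky silyl chloride at low temperature; the masking prevents attack of the primary oxygens on a benzylic carbon in step 6.

Step 6
Reactants: 8 C2-symmetric diol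
Product: 10 (2S,3S,4S,5R)-2,5-bis[4-(tert-butyldimethylsilyloxy)-3,5-dimethoxyphenyl]-3,4-bis[(tert-butyldimethylsilyloxy)methyl]oxolane, via alkoxytriphenylphosphonium ion 9 (not isolated)
Conditions: PPh3, DIAD, toluene, 0 °C to rt
Reagents that add atoms: none
Why: Mitsunobu cyclodehydration of a 1,4-diol: one benzylic hydroxyl becomes the oxyphosphonium ion 9 and the other displaces Ph3PO in a 5-exo-tet SN2 reaction with inversion, which turns that (R)-carbinol carbon into the (S)-configured C2 and so creates the 2,3-cis relationship; because 8 is C2-symmetric, activation of either hydroxyl gives the same product. The non-polar solvent and the weak para donation of a silyloxy group twisted out of plane by two flanking methoxy groups should keep the displacement from turning into an ionisation.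

Step 7
Reactants: 10 tetrasilyl ether
Product: 11 [(2S,3S,4S,5R)-2,5-bis(4-hydroxy-3,5-dimethoxyphenyl)oxolane-3,4-diyl]dimethanol
Conditions: Bu4NF, AcOH, THF, 0 °C to rt
Reagents that add atoms: none
Why: Fluoride-induced cleavage of all four Si–O bonds in one operation; the AcOH buffer releases the phenols as phenols and not as phenoxides, and the absence of strong acid and of hydrogenation conditions leaves the doubly benzylic ring ether and its stereocentres untouched.

## Compound list

1 | sinapic acid, (E)-3-(4-hydroxy-3,5-dimethoxyphenyl)prop-2-enoic acid | COc1cc(/C=C/C(=O)O)cc(OC)c1O | starting material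
2 | rac-(2S,3S)-2,3-bis[(3,5-dimethoxy-4-oxocyclohexa-2,5-dien-1-ylidene)methyl]butanedioic acid (racemate, one enantiomer drawn) | OC(=O)[C@@H](C=C1C=C(OC)C(=O)C(OC)=C1)[C@H](C=C1C=C(OC)C(=O)C(OC)=C1)C(=O)O | intermediate
3 | rac-(1R,2R,5R,6R)-2,6-bis(4-hydroxy-3,5-dimethoxyphenyl)-3,7-dioxabicyclo[3.3.0]octane-4,8-dione (racemate, one enantiomer drawn) | O=C1O[C@@H](c3cc(OC)c(O)c(OC)c3)[C@H]2[C@@H]1[C@H](c4cc(OC)c(O)c(OC)c4)OC2=O | intermediate
4 | tert-butyldimethylsilyl chloride | CC(C)(C)[Si](C)(C)Cl | starting material
5 | rac-(1R,2R,5R,6R)-2,6-bis[4-(tert-butyldimethylsilyloxy)-3,5-dimethoxyphenyl]-3,7-dioxabicyclo[3.3.0]octane-4,8-dione (racemate, one enantiomer drawn) | O=C1O[C@@H](c3cc(OC)c(O[Si](C)(C)C(C)(C)C)c(OC)c3)[C@H]2[C@@H]1[C@H](c4cc(OC)c(O[Si](C)(C)C(C)(C)C)c(OC)c4)OC2=O | intermediate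
6 | (1R,2R,5R,6R)-2,6-bis[4-(tert-butyldimethylsilyloxy)-3,5-dimethoxyphenyl]-3,7-dioxabicyclo[3.3.0]octane-4,8-dione | O=C1O[C@@H](c3cc(OC)c(O[Si](C)(C)C(C)(C)C)c(OC)c3)[C@H]2[C@@H]1[C@H](c4cc(OC)c(O[Si](C)(C)C(C)(C)C)c(OC)c4)OC2=O | intermediate
7 | (1R,2S,3S,4R)-1,4-bis[4-(tert-butyldimethylsilyloxy)-3,5-dimethoxyphenyl]-2,3-bis(hydroxymethyl)butane-1,4-diol | O[C@@H](c1cc(OC)c(O[Si](C)(C)C(C)(C)C)c(OC)c1)[C@H](CO)[C@@H](CO)[C@@H](O)c1cc(OC)c(O[Si](C)(C)C(C)(C)C)c(OC)c1 | intermediate
8 | (1R,2S,3S,4R)-1,4-bis[4-(tert-butyldimethylsilyloxy)-3,5-dimethoxyphenyl]-2,3-bis[(tert-butyldimethylsilyloxy)methyl]butane-1,4-diol | O[C@@H](c1cc(OC)c(O[Si](C)(C)C(C)(C)C)c(OC)c1)[C@H](CO[Si](C)(C)C(C)(C)C)[C@@H](CO[Si](C)(C)C(C)(C)C)[C@@H](O)c1cc(OC)c(O[Si](C)(C)C(C)(C)C)c(OC)c1 | intermediate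
9 | {(1R,2S,3S,4R)-4-hydroxy-1,4-bis[4-(tert-butyldimethylsilyloxy)-3,5-dimethoxyphenyl]-2,3-bis[(tert-butyldimethylsilyloxy)methyl]butoxy}triphenylphosphonium, as its diisopropyl hydrazine-1,2-dicarboxylate salt | O[C@@H](c1cc(OC)c(O[Si](C)(C)C(C)(C)C)c(OC)c1)[C@H](CO[Si](C)(C)C(C)(C)C)[C@@H](CO[Si](C)(C)C(C)(C)C)[C@@H](O[P+](c1ccccc1)(c1ccccc1)c1ccccc1)c1cc(OC)c(O[Si](C)(C)C(C)(C)C)c(OC)c1.CC(C)OC(=O)N[N-]C(=O)OC(C)C | intermediate
10 | (2S,3S,4S,5R)-2,5-bis[4-(tert-butyldimethylsilyloxy)-3,5-dimethoxyphenyl]-3,4-bis[(tert-butyldimethylsilyloxy)methyl]oxolane | COc1cc([C@H]2O[C@@H](c3cc(OC)c(O[Si](C)(C)C(C)(C)C)c(OC)c3)[C@H](CO[Si](C)(C)C(C)(C)C)[C@H]2CO[Si](C)(C)C(C)(C)C)cc(OC)c1O[Si](C)(C)C(C)(C)C | intermediate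
11 | [(2S,3S,4S,5R)-2,5-bis(4-hydroxy-3,5-dimethoxyphenyl)oxolane-3,4-diyl]dimethanol | COc1cc([C@H]2O[C@@H](c3cc(OC)c(O)c(OC)c3)[C@H](CO)[C@H]2CO)cc(OC)c1O | target

## Step count and least certain steps

Total step count: 7. Longest linear sequence: 7 steps (1 to 11).

Step 1 (key step). The amount of 3 may be cut down by several processes:
- over-oxidation of the product phenols to quinones and oligomers;
- radical pairing in the unlike sense or through the phenol oxygen, neither of which can close two lactones;
- rearrangement of the dilactone to the aryldihydronaphthalene diacid if the pH drifts upward.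

The fallback builds the same bicycle by two aldol reactions instead of a radical pairing. It leaves 1 aside and sets out from 4 and commercial syringaldehyde, which are joined (imidazole, DMF) to 4-(tert-butyldimethylsilyloxy)-3,5-dimethoxybenzaldehyde F1. Dilithiated N,N,N′,N′-tetramethylsuccinamide (LiN(i-Pr)2, THF, −78 °C) is added to two equivalents of F1 to give the bis(hydroxy amide) F2. Acid-promoted lactonisation (TsOH, toluene, heat) then closes both rings with loss of dimethylamine, under conditions in which the benzylic centres can settle in the exo arrangement. The fallback comes back to the route at 5.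

Step 6. The oxyphosphonium ion may ionise to a benzylic cation before it is displaced, which would give ring closure without inversion and hence the all-trans isomer. Elimination to a styrene and participation of a silyl ether oxygen are further ways of loss.

Step 3. The separation factor or the loading capacity on the chiral phase may be too low for useful throughput. The fallback is a resolution through covalent diastereomers and sets out from 5. The racemate is taken through the conditions of steps 4 and 5 to the racemic tetraol rac-7 F3 and the racemic diol rac-8 F4. Both benzylic hydroxyls are esterified with (S)-2-methoxy-2-phenylacetic acid (N,N′-dicyclohexylcarbodiimide, 4-dimethylaminopyridine, 0 °C). This gives two diastereomers: the bis[(S)-2-methoxy-2-phenylacetate] of the (1R,2S,3S,4R)-diol F5 and the bis[(S)-2-methoxy-2-phenylacetate] of the (1S,2R,3R,4S)-diol F6. They are separated on silica or by crystallisation. Reductive cleavage of F5 with i-Bu2AlH (CH2Cl2, −78 °C) spares all silyl ethers. The fallback comes back to the route at 8.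

Step 2. The lactone may open by 1,6-elimination if phenoxide character develops, and silylation of the doubly flanked phenols may stay incomplete. The fallback postpones silylation until the lactones are gone and sets out from 3. Ac2O in pyridine gives the racemic diacetate rac-(1R,2R,5R,6R)-2,6-bis(4-acetoxy-3,5-dimethoxyphenyl)-3,7-dioxabicyclo[3.3.0]octane-4,8-dione F7. It is resolved on the chiral phase of step 3 to the (1R,2R,5R,6R)-diacetate F8. LiAlH4 in THF reduces both lactones and removes both acetates to give (1R,2S,3S,4R)-1,4-bis(4-hydroxy-3,5-dimethoxyphenyl)-2,3-bis(hydroxymethyl)butane-1,4-diol F9. TBSCl (about four equivalents) with imidazole then silylates the two phenols and the two primary alcohols in one operation. The fallback comes back to the route at 8.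

## Further compounds

F1 | step 1 | 4-(tert-butyldimethylsilyloxy)-3,5-dimethoxybenzaldehyde | COc1cc(C=O)cc(OC)c1O[Si](C)(C)C(C)(C)C
F2 | step 1 | rac-(2R,3R)-2,3-bis{(R)-[4-(tert-butyldimethylsilyloxy)-3,5-dimethoxyphenyl](hydroxy)methyl}-N,N,N′,N′-tetramethylbutanediamide (racemate, one enantiomer drawn) | O[C@@H](c1cc(OC)c(O[Si](C)(C)C(C)(C)C)c(OC)c1)[C@H](C(=O)N(C)C)[C@@H](C(=O)N(C)C)[C@@H](O)c1cc(OC)c(O[Si](C)(C)C(C)(C)C)c(OC)c1
F3 | step 3 | rac-(1R,2S,3S,4R)-1,4-bis[4-(tert-butyldimethylsilyloxy)-3,5-dimethoxyphenyl]-2,3-bis(hydroxymethyl)butane-1,4-diol (racemate, one enantiomer drawn) | O[C@@H](c1cc(OC)c(O[Si](C)(C)C(C)(C)C)c(OC)c1)[C@H](CO)[C@@H](CO)[C@@H](O)c1cc(OC)c(O[Si](C)(C)C(C)(C)C)c(OC)c1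
F4 | step 3 | rac-(1R,2S,3S,4R)-1,4-bis[4-(tert-butyldimethylsilyloxy)-3,5-dimethoxyphenyl]-2,3-bis[(tert-butyldimethylsilyloxy)methyl]butane-1,4-diol (racemate, one enantiomer drawn) | O[C@@H](c1cc(OC)c(O[Si](C)(C)C(C)(C)C)c(OC)c1)[C@H](CO[Si](C)(C)C(C)(C)C)[C@@H](CO[Si](C)(C)C(C)(C)C)[C@@H](O)c1cc(OC)c(O[Si](C)(C)C(C)(C)C)c(OC)c1
F5 | step 3 | bis[(S)-2-methoxy-2-phenylacetate] of the (1R,2S,3S,4R)-diol 8 | CO[C@@H](c1ccccc1)C(=O)O[C@@H](c1cc(OC)c(O[Si](C)(C)C(C)(C)C)c(OC)c1)[C@H](CO[Si](C)(C)C(C)(C)C)[C@@H](CO[Si](C)(C)C(C)(C)C)[C@@H](OC(=O)[C@@H](OC)c1ccccc1)c1cc(OC)c(O[Si](C)(C)C(C)(C)C)c(OC)c1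
F6 | step 3 | bis[(S)-2-methoxy-2-phenylacetate] of the (1S,2R,3R,4S)-diol | CO[C@@H](c1ccccc1)C(=O)O[C@H](c1cc(OC)c(O[Si](C)(C)C(C)(C)C)c(OC)c1)[C@@H](CO[Si](C)(C)C(C)(C)C)[C@H](CO[Si](C)(C)C(C)(C)C)[C@H](OC(=O)[C@@H](OC)c1ccccc1)c1cc(OC)c(O[Si](C)(C)C(C)(C)C)c(OC)c1
F7 | step 2 | rac-(1R,2R,5R,6R)-2,6-bis(4-acetoxy-3,5-dimethoxyphenyl)-3,7-dioxabicyclo[3.3.0]octane-4,8-dione (racemate, one enantiomer drawn) | O=C1O[C@@H](c3cc(OC)c(OC(C)=O)c(OC)c3)[C@H]2[C@@H]1[C@H](c4cc(OC)c(OC(C)=O)c(OC)c4)OC2=O
F8 | step 2 | (1R,2R,5R,6R)-2,6-bis(4-acetoxy-3,5-dimethoxyphenyl)-3,7-dioxabicyclo[3.3.0]octane-4,8-dione | O=C1O[C@@H](c3cc(OC)c(OC(C)=O)c(OC)c3)[C@H]2[C@@H]1[C@H](c4cc(OC)c(OC(C)=O)c(OC)c4)OC2=O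
F9 | step 2 | (1R,2S,3S,4R)-1,4-bis(4-hydroxy-3,5-dimethoxyphenyl)-2,3-bis(hydroxymethyl)butane-1,4-diol | O[C@@H](c1cc(OC)c(O)c(OC)c1)[C@H](CO)[C@@H](CO)[C@@H](O)c1cc(OC)c(O)c(OC)c1
A1 | alternative 1 | (2S,3S)-1,4-bis(4-benzyloxy-3,5-dimethoxyphenyl)-2,3-bis(benzyloxymethyl)butane-1,4-dione | COc1cc(cc(OC)c1OCc1ccccc1)C(=O)[C@H](COCc1ccccc1)[C@@H](COCc1ccccc1)C(=O)c1cc(OC)c(OCc2ccccc2)c(OC)c1
A2 | alternative 1 | (2S,3S)-2,3-bis(benzyloxymethyl)-N,N′-dimethoxy-N,N′-dimethylbutanediamide | CON(C)C(=O)[C@H](COCc1ccccc1)[C@@H](COCc1ccccc1)C(=O)N(C)OC
A3 | alternative 1 | (4-benzyloxy-3,5-dimethoxyphenyl)lithium | [Li]c1cc(OC)c(OCc2ccccc2)c(OC)c1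
A4 | alternative 2 | 2,5-cis-bis(4-benzyloxy-3,5-dimethoxyphenyl)-4-[(tert-butyldimethylsilyloxy)methyl]oxolane-3-carbaldehyde with the target configuration at all four ring carbons | COc1cc([C@H]2O[C@@H](c3cc(OC)c(OCc4ccccc4)c(OC)c3)[C@H](CO[Si](C)(C)C(C)(C)C)[C@H]2C=O)cc(OC)c1OCc1ccccc1
A5 | alternative 2 | (4R,5S)-2,4-bis(4-benzyloxy-3,5-dimethoxyphenyl)-5-[(tert-butyldimethylsilyloxy)methyl]-4,5-dihydro-1,3-dioxepine (acetal carbon as either epimer) | COc1cc(C2O[C@@H](c3cc(OC)c(OCc4ccccc4)c(OC)c3)[C@H](CO[Si](C)(C)C(C)(C)C)C=CO2)cc(OC)c1OCc1ccccc1
A6 | alternative 3 | methyl trans-2,5-bis(4-benzyloxy-3,5-dimethoxyphenyl)-4-[(tert-butyldimethylsilyloxy)methyl]-4,5-dihydrofuran-3-carboxylate (enantiomer as drawn) | COC(=O)C1=C(c2cc(OC)c(OCc3ccccc3)c(OC)c2)O[C@@H](c2cc(OC)c(OCc3ccccc3)c(OC)c2)[C@@H]1CO[Si](C)(C)C(C)(C)C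
A7 | alternative 3 | methyl 2-(4-benzyloxy-3,5-dimethoxybenzoyl)-4-(tert-butyldimethylsilyloxy)but-2-enoate | COC(=O)C(=CCO[Si](C)(C)C(C)(C)C)C(=O)c1cc(OC)c(OCc2ccccc2)c(OC)c1
A8 | alternative 3 | (4-benzyloxy-3,5-dimethoxyphenyl)methylide of (2R,5R)-2,5-dimethylthiolan-1-ium | C[C@@H]1CC[C@@H](C)[S+]1[CH-]c1cc(OC)c(OCc2ccccc2)c(OC)c1
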